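**Assumption:** the target is taken as the drawn enantiomer, (1S,5R,6S,8aR) in naphthalene numbering; in the text carbons are cited in halimane numbering (ring A = C1–C5 and C10, ring B = C5–C10, side chain C11–C15 with the C16 methyl, C19 = carboxyl carbon).

## Retrosynthetic overview

1. Target 20 ⇐ acetylation of allylic alcohol 19 ⇐ C12–C13 bond by nickel-electrocatalytic decarboxylative alkenylation of diacid 14 (chain acid only) with (E)-3-iodobut-2-en-1-ol 17.
2. 14 ⇐ excision of a sacrificial C6 isopropenyl group and ester hydrolysis from Diels–Alder adduct 10.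
3. Ring A (C4, C5 and the C1=C10 alkene) ⇐ Diels–Alder reaction of the ring B vinyl diene 8 with methacrolein; ring A is formed last, on the finished ring B.
4. Ring B with C8 and C9 ⇐ (S)-carvone 1 by conjugate methylation and enolate Michael addition; the carvone stereocenter controls every other centre and is then removed.

## Route

Step 1
Reactants: 1 (S)-(+)-carvone; 2 methyl acrylate
Product: 4 methyl 3-[(1R,2S,4S)-1,2-dimethyl-6-oxo-4-(prop-1-en-2-yl)cyclohexyl]propanoate, via bromomagnesium enolate 3 (not isolated)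
Conditions: MeMgBr (1.1 equiv), CuBr·SMe2 (5 mol %), THF, −40 °C; then 2, DMPU, −78 to −20 °C; H2O quench
Reagents that add atoms: methylmagnesium bromide (MeMgBr), C[Mg]Br
Why: Copper-catalysed conjugate addition puts the methyl on C8 trans to the isopropenyl group, and the regiodefined enolate then adds to the acrylate (tandem conjugate addition–Michael reaction) at C9 anti to the pseudoaxial C8 methyl, giving the cis-dimethyl quaternary centre.

Step 2
Reactants: 4 methyl 3-[(1R,2S,4S)-1,2-dimethyl-6-oxo-4-(prop-1-en-2-yl)cyclohexyl]propanoate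
Product: 6 methyl 3-[(1R,4S,6S)-1,6-dimethyl-4-(prop-1-en-2-yl)-2-(trifluoromethanesulfonyloxy)cyclohex-2-en-1-yl]propanoate, via potassium enolate 5 (not isolated)
Conditions: KN(SiMe3)2 (1.05 equiv), THF, −78 °C; then PhNTf2, −78 to 0 °C
Reagents that add atoms: N-phenylbis(trifluoromethanesulfonimide), O=S(=O)(N(c1ccccc1)S(=O)(=O)C(F)(F)F)C(F)(F)F
Why: The ketone is enolisable only towards C5 (C9 is quaternary) and is far more acidic than the ester, so enol triflate formation gives the C5=C10 triflate regiospecifically without touching a stereocenter.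

Step 3
Reactants: 6 methyl 3-[(1R,4S,6S)-1,6-dimethyl-4-(prop-1-en-2-yl)-2-(trifluoromethanesulfonyloxy)cyclohex-2-en-1-yl]propanoate; 7 2-ethenyl-4,4,5,5-tetramethyl-1,3,2-dioxaborolane
Product: 8 methyl 3-[(1R,4S,6S)-2-ethenyl-1,6-dimethyl-4-(prop-1-en-2-yl)cyclohex-2-en-1-yl]propanoate
Conditions: Pd(PPh3)4 (5 mol %), K3PO4, 1,4-dioxane/H2O, 80 °C
Reagents that add atoms: none
Why: Suzuki–Miyaura coupling of an enol triflate with a vinylboronate is reliable next to a quaternary carbon, tolerates the ester, and installs C1–C2 as the s-cis-disposed diene.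

Step 4
Reactants: 8 methyl 3-[(1R,4S,6S)-2-ethenyl-1,6-dimethyl-4-(prop-1-en-2-yl)cyclohex-2-en-1-yl]propanoate; 9 methacrolein
Product: 10 methyl 3-[(1R,2S,4S,4aR,5S)-5-formyl-1,2,5-trimethyl-4-(prop-1-en-2-yl)-1,2,3,4,4a,5,6,7-octahydronaphthalen-1-yl]propanoate
Conditions: Me2AlCl (2 equiv), CH2Cl2, −78 to −20 °C; aq NaHCO3
Reagents that add atoms: none
Why: Lewis-acid-promoted Diels–Alder reaction with ortho regiochemistry (C4 to C5, C3 to C2) and an endo-formyl transition state; the dienophile bonds to C5 on the face of the C8 and C9 methyls because the other face carries a pseudoaxial allylic group in either half-chair (the C9 chain or the C6 isopropenyl), which sets C5 (H trans to the new bond) and C4 (formyl trans to H5) and places the alkene at C1=C10.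

Step 5
Reactants: 10 methyl 3-[(1R,2S,4S,4aR,5S)-5-formyl-1,2,5-trimethyl-4-(prop-1-en-2-yl)-1,2,3,4,4a,5,6,7-octahydronaphthalen-1-yl]propanoate
Product: 11 (1S,5R,6S,8S,8aR)-5-(3-methoxy-3-oxopropyl)-1,5,6-trimethyl-8-(prop-1-en-2-yl)-1,2,3,5,6,7,8,8a-octahydronaphthalene-1-carboxylic acid
Conditions: NaClO2, NaH2PO4, 2-methylbut-2-ene (excess), t-BuOH/H2O, 0 °C to rt
Reagents that add atoms: sodium chlorite (NaClO2), [Na+].[O-]Cl=O
Why: Pinnick oxidation converts the non-enolisable neopentyl aldehyde into the acid while the scavenger protects both alkenes, and no stereocenter is involved.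

Step 6
Reactants: 11 (1S,5R,6S,8S,8aR)-5-(3-methoxy-3-oxopropyl)-1,5,6-trimethyl-8-(prop-1-en-2-yl)-1,2,3,5,6,7,8,8a-octahydronaphthalene-1-carboxylic acid
Product: 13 (1S,5R,6S,8aR)-5-(3-methoxy-3-oxopropyl)-1,5,6-trimethyl-1,2,3,5,6,7,8,8a-octahydronaphthalene-1-carboxylic acid, via methoxy hydroperoxide 12 (not isolated)
Conditions: O3, CH2Cl2/MeOH, −78 °C (Sudan Red 7B end point); then FeSO4·7H2O (1.2 equiv), PhSH (3 equiv), −78 °C to rt
Reagents that add atoms: none
Why: Ozonolytic hydrodealkenylation (Criegee ozonolysis in methanol, then divalent-iron-induced alkoxy-radical β-scission and hydrogen-atom transfer from the thiol) excises the controlling isopropenyl group, while the C1=C10 alkene is shielded on both faces (axial C8 methyl and C19 carboxyl on one, axial C9 chain on the other); C6 becomes CH2, so no stereocenter is at stake.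

Step 7
Reactants: 13 (1S,5R,6S,8aR)-5-(3-methoxy-3-oxopropyl)-1,5,6-trimethyl-1,2,3,5,6,7,8,8a-octahydronaphthalene-1-carboxylic acid
Product: 14 (1S,5R,6S,8aR)-5-(2-carboxyethyl)-1,5,6-trimethyl-1,2,3,5,6,7,8,8a-octahydronaphthalene-1-carboxylic acid
Conditions: LiOH, THF/MeOH/H2O, rt; then 1 M HCl to pH 3, 0 °C
Reagents that add atoms: lithium hydroxide (LiOH), [Li+].[OH-]
Why: Saponification of the unhindered primary methyl ester is routine, and the cold, brief acidification avoids lactonisation of the γ,δ-unsaturated acid.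

Step 8
Reactants: 15 but-2-yn-1-ol
Product: 17 (E)-3-iodobut-2-en-1-ol, via alkenylzirconocene 16 (not isolated)
Conditions: Cp2Zr(H)Cl (2.2 equiv), THF, rt; then I2, 0 °C
Reagents that add atoms: iodine, II
Why: Hydrozirconation is a syn addition that, after equilibration, places zirconium on the less hindered methyl-bearing alkyne carbon, and iodinolysis with retention gives the E alkenyl iodide (iodine trans to CH2OH).

Step 9
Reactants: 14 (1S,5R,6S,8aR)-5-(2-carboxyethyl)-1,5,6-trimethyl-1,2,3,5,6,7,8,8a-octahydronaphthalene-1-carboxylic acid; 17 (E)-3-iodobut-2-en-1-ol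
Product: 19 (1S,5R,6S,8aR)-5-[(3E)-5-hydroxy-3-methylpent-3-en-1-yl]-1,5,6-trimethyl-1,2,3,5,6,7,8,8a-octahydronaphthalene-1-carboxylic acid, via N-acyloxyphthalimide ester 18 (not isolated)
Conditions: N-hydroxyphthalimide (1.0 equiv), N,N′-diisopropylcarbodiimide (1.0 equiv), THF, 0 °C; then 17 (2 equiv), NiCl2·6H2O (20 mol %), 2,2′-bipyridine (20 mol %), AgNO3 (30 mol %), LiCl, DMF, Mg anode, reticulated vitreous carbon cathode, 5 mA, rt
Reagents that add atoms: none
Why: Proposed new method: site-selective one-pot redox-active-ester formation and nickel-electrocatalytic decarboxylative alkenylation of an unprotected diacid with a hydroxyl-bearing alkenyl iodide — one equivalent of carbodiimide and N-hydroxyphthalimide acylates only the unhindered primary chain acid (the axial α-quaternary C19 acid reacts far more slowly and stays as its magnesium carboxylate), cathodically generated low-valent nickel–bipyridine reduces ester 18 by single-electron transfer to release CO2 and the primary C12 radical, zerovalent nickel inserts into the C–I bond of 17 with retention of the E geometry, and radical capture followed by reductive elimination from trivalent nickel forges C12–C13 without touching a stereocenter; the closest known reaction type is the nickel-electrocatalytic decarboxylative alkenylation of pre-formed redox-active esters of mono-acids.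

Step 10
Reactants: 19 (1S,5R,6S,8aR)-5-[(3E)-5-hydroxy-3-methylpent-3-en-1-yl]-1,5,6-trimethyl-1,2,3,5,6,7,8,8a-octahydronaphthalene-1-carboxylic acid
Product: 20 (1S,5R,6S,8aR)-5-[(3E)-5-(acetyloxy)-3-methylpent-3-en-1-yl]-1,5,6-trimethyl-1,2,3,5,6,7,8,8a-octahydronaphthalene-1-carboxylic acid
Conditions: Ac2O (1.5 equiv), pyridine, DMAP (cat.), CH2Cl2, 0 °C; aq NaHCO3, then pH 4
Reagents that add atoms: acetic anhydride, CC(=O)OC(C)=O
Why: Nucleophilic acyl substitution (DMAP-catalysed acetylation) esterifies the primary allylic alcohol, and any mixed anhydride at the hindered acid is hydrolysed in the bicarbonate work-up.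

## Compound list

1 | (S)-(+)-carvone, (5S)-2-methyl-5-(prop-1-en-2-yl)cyclohex-2-en-1-one | CC1=CC[C@@H](CC1=O)C(C)=C | starting material
2 | methyl acrylate | C=CC(=O)OC | starting material
3 | bromomagnesium (3S,5S)-2,3-dimethyl-5-(prop-1-en-2-yl)cyclohex-1-en-1-olate | CC1=C(O[Mg]Br)C[C@@H](C(C)=C)C[C@@H]1C | intermediate
4 | methyl 3-[(1R,2S,4S)-1,2-dimethyl-6-oxo-4-(prop-1-en-2-yl)cyclohexyl]propanoate | COC(=O)CC[C@@]1(C)C(=O)C[C@@H](C(C)=C)C[C@@H]1C | intermediate
5 | potassium (3S,5S,6R)-6-(3-methoxy-3-oxopropyl)-5,6-dimethyl-3-(prop-1-en-2-yl)cyclohex-1-en-1-olate | COC(=O)CC[C@@]1(C)C([O-])=C[C@@H](C(C)=C)C[C@@H]1C.[K+] | intermediate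
6 | methyl 3-[(1R,4S,6S)-1,6-dimethyl-4-(prop-1-en-2-yl)-2-(trifluoromethanesulfonyloxy)cyclohex-2-en-1-yl]propanoate | COC(=O)CC[C@@]1(C)C(OS(=O)(=O)C(F)(F)F)=C[C@@H](C(C)=C)C[C@@H]1C | intermediate
7 | 2-ethenyl-4,4,5,5-tetramethyl-1,3,2-dioxaborolane | C=CB1OC(C)(C)C(C)(C)O1 | starting material
8 | methyl 3-[(1R,4S,6S)-2-ethenyl-1,6-dimethyl-4-(prop-1-en-2-yl)cyclohex-2-en-1-yl]propanoate | COC(=O)CC[C@@]1(C)C(C=C)=C[C@@H](C(C)=C)C[C@@H]1C | intermediate
9 | methacrolein, 2-methylprop-2-enal | CC(=C)C=O | starting material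
10 | methyl 3-[(1R,2S,4S,4aR,5S)-5-formyl-1,2,5-trimethyl-4-(prop-1-en-2-yl)-1,2,3,4,4a,5,6,7-octahydronaphthalen-1-yl]propanoate | COC(=O)CC[C@@]1(C)C2=CCC[C@](C)(C=O)[C@@H]2[C@@H](C(C)=C)C[C@@H]1C | intermediate
11 | (1S,5R,6S,8S,8aR)-5-(3-methoxy-3-oxopropyl)-1,5,6-trimethyl-8-(prop-1-en-2-yl)-1,2,3,5,6,7,8,8a-octahydronaphthalene-1-carboxylic acid | COC(=O)CC[C@@]1(C)C2=CCC[C@](C)(C(=O)O)[C@@H]2[C@@H](C(C)=C)C[C@@H]1C | intermediate
12 | (1S,5R,6S,8S,8aR)-8-(1-hydroperoxy-1-methoxyethyl)-5-(3-methoxy-3-oxopropyl)-1,5,6-trimethyl-1,2,3,5,6,7,8,8a-octahydronaphthalene-1-carboxylic acid (both epimers at the peroxy carbon) | COC(=O)CC[C@@]1(C)C2=CCC[C@](C)(C(=O)O)[C@@H]2[C@@H](C(C)(OC)OO)C[C@@H]1C | intermediate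
13 | (1S,5R,6S,8aR)-5-(3-methoxy-3-oxopropyl)-1,5,6-trimethyl-1,2,3,5,6,7,8,8a-octahydronaphthalene-1-carboxylic acid | COC(=O)CC[C@@]1(C)C2=CCC[C@](C)(C(=O)O)[C@@H]2CC[C@@H]1C | intermediate
14 | (1S,5R,6S,8aR)-5-(2-carboxyethyl)-1,5,6-trimethyl-1,2,3,5,6,7,8,8a-octahydronaphthalene-1-carboxylic acid | OC(=O)CC[C@@]1(C)C2=CCC[C@](C)(C(=O)O)[C@@H]2CC[C@@H]1C | intermediate
15 | but-2-yn-1-ol | CC#CCO | starting material
16 | chloro[(2E)-4-{[chlorobis(cyclopentadienyl)zirconio]oxy}but-2-en-2-yl]bis(cyclopentadienyl)zirconium | C/C(=C\CO[Zr](Cl)(C1C=CC=C1)C1C=CC=C1)[Zr](Cl)(C1C=CC=C1)C1C=CC=C1 | intermediate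
17 | (E)-3-iodobut-2-en-1-ol | C/C(I)=C\CO | intermediate
18 | (1S,5R,6S,8aR)-5-{3-[(1,3-dioxoisoindolin-2-yl)oxy]-3-oxopropyl}-1,5,6-trimethyl-1,2,3,5,6,7,8,8a-octahydronaphthalene-1-carboxylic acid | O=C(CC[C@@]1(C)C2=CCC[C@](C)(C(=O)O)[C@@H]2CC[C@@H]1C)ON1C(=O)c2ccccc2C1=O | intermediate
19 | (1S,5R,6S,8aR)-5-[(3E)-5-hydroxy-3-methylpent-3-en-1-yl]-1,5,6-trimethyl-1,2,3,5,6,7,8,8a-octahydronaphthalene-1-carboxylic acid | OC/C=C(\C)CC[C@@]1(C)C2=CCC[C@](C)(C(=O)O)[C@@H]2CC[C@@H]1C | intermediate
20 | (1S,5R,6S,8aR)-5-[(3E)-5-(acetyloxy)-3-methylpent-3-en-1-yl]-1,5,6-trimethyl-1,2,3,5,6,7,8,8a-octahydronaphthalene-1-carboxylic acid | CC(=O)OC/C=C(\C)CC[C@@]1(C)C2=CCC[C@](C)(C(=O)O)[C@@H]2CC[C@@H]1C | target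

## Step count and risks

Total steps: 10. Longest linear sequence: 9 (steps 1 to 7, then 9 and 10); step 8 makes the side-chain fragment.

**Step 4 (Diels–Alder).** The facial and endo selectivity of a methacrolein cycloaddition at the hindered diene terminus is the least certain point, and an exo transition state would give the C4 epimer. The fallback sets out from 8: Diels–Alder reaction with the more reactive acrolein (Me2AlCl, CH2Cl2, −78 °C) gives the des-methyl aldehyde F1 as a mixture at C4, which does not matter. Enolisation with KN(SiMe3)2 at −78 °C (the aldehyde is far more acidic than the ester) and methylation with MeI from the equatorial side, trans to the C5–C6 bond, then installs the C4 methyl. This comes back to the route at 10, with C4 set by enolate alkylation instead of by endo/exo selection.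

**Step 6 (chemoselective ozonolysis).** Ozone could also attack the C1=C10 alkene. The fallback sets out from 11: iodolactonisation (I2, NaHCO3, MeCN/H2O) gives the iodolactone F2, which masks the ring alkene and the acid at once. The same ozonolysis and FeSO4·7H2O/PhSH fragmentation, now with no competing alkene, gives the de-isopropenylated iodolactone F3. Zn dust in AcOH then restores the alkene and the acid by reductive elimination and comes back to the route at 13.

**Step 9 (proposed new coupling).** Mono-activation of the diacid may not be clean, or the free acid may interfere at nickel. The fallback uses known carbonyl-olefination chemistry and keeps the ester carbon as C13 instead of excising it. It sets out from 13: MeNHOMe·HCl with i-PrMgCl gives the Weinreb amide F4, and MeMgBr gives the methyl ketone F5. Horner–Wadsworth–Emmons olefination with triethyl phosphonoacetate and NaH gives the E enoate F6, with the minor Z isomer removed by chromatography. Reduction with i-Bu2AlH at −78 °C gives the allylic alcohol and comes back to the route at 19.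

Further compounds
F1 | step 4 | methyl 3-[(1R,2S,4S,4aS)-5-formyl-1,2-dimethyl-4-(prop-1-en-2-yl)-1,2,3,4,4a,5,6,7-octahydronaphthalen-1-yl]propanoate (both C5 epimers of the naphthalene numbering, that is C4 of the halimane numbering) | COC(=O)CC[C@@]1(C)C2=CCCC(C=O)[C@@H]2[C@@H](C(C)=C)C[C@@H]1C
F2 | step 6 | iodolactone of 11: γ-lactone from the C19 carboxyl to C10 on the methyl-bearing face, iodine at C1 on the opposite face, isopropenyl and methyl ester retained | COC(=O)CC[C@@]1(C)[C@@]2(OC3=O)[C@@H](I)CC[C@@]3(C)[C@@H]2[C@@H](C(C)=C)C[C@@H]1C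
F3 | step 6 | iodolactone of 13: the same γ-lactone and C1 iodide with C6 as CH2 | COC(=O)CC[C@@]1(C)[C@@]2(OC3=O)[C@@H](I)CC[C@@]3(C)[C@@H]2CC[C@@H]1C
F4 | step 9 | (1S,5R,6S,8aR)-5-{3-[methoxy(methyl)amino]-3-oxopropyl}-1,5,6-trimethyl-1,2,3,5,6,7,8,8a-octahydronaphthalene-1-carboxylic acid | CON(C)C(=O)CC[C@@]1(C)C2=CCC[C@](C)(C(=O)O)[C@@H]2CC[C@@H]1C
F5 | step 9 | (1S,5R,6S,8aR)-1,5,6-trimethyl-5-(3-oxobutyl)-1,2,3,5,6,7,8,8a-octahydronaphthalene-1-carboxylic acid | CC(=O)CC[C@@]1(C)C2=CCC[C@](C)(C(=O)O)[C@@H]2CC[C@@H]1C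
F6 | step 9 | (1S,5R,6S,8aR)-5-[(3E)-5-ethoxy-3-methyl-5-oxopent-3-en-1-yl]-1,5,6-trimethyl-1,2,3,5,6,7,8,8a-octahydronaphthalene-1-carboxylic acid | CCOC(=O)/C=C(\C)CC[C@@]1(C)C2=CCC[C@](C)(C(=O)O)[C@@H]2CC[C@@H]1C
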